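**Plan**

- Retrosynthesis: the four benzyl ethers and two acetates are removed first. The cis CH2O arms on C3 and C4 of the tetrahydrofuran (ring A: O1, C2, C3, C4, C5) are then tied into a second five-membered ring (ring B). Ring B is a cyclic methyl acetal that holds the C3 arm at the aldehyde level.
- Enabling feature: C2 is an aldehyde-level carbon bonded to both O1 and C3. C3 lies next to the ring-B acetal carbon, so it is the β-carbon of a 2,3-dihydrofuran. O1–C2 and C2–C3 are therefore cut in one operation, giving an aryl aldehyde dimethyl acetal and an aryl(2,3-dihydrofuran-3-yl)methanol.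
- The carbinol is cut at C4–C5 by a syn aldol between a pent-4-enoyl imide and the same aryl aldehyde. The vinyl group is the masked enol-ether CH.
- Forward order: C4–C5 (aldol), ring B (alkene cleavage, lactol, dehydration), ring A (key step). Ring B is then reopened by hydrolysis/reduction, followed by acetylation and debenzylation.
- Stereochemistry: C4/C5 come from the chair transition state of the Z-boron enolate. C3 comes from the enforced cis fusion of rings A and B. C2 comes from the convex-face preference of the bicycle under reversible closure.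

Key step: step 9

Assumption: with the (2R,3S,4R,5S) configuration and pairwise identical substituents, the target has a mirror plane through O1 and the C3–C4 midpoint (meso, achiral). Chiral intermediates are therefore made as racemates, and their SMILES show one enantiomer with the correct relative configuration.

**Step 1**
Reactants: 1 oxazolidin-2-one; 2 pent-4-enoyl chloride
Product: 3 3-(pent-4-enoyl)oxazolidin-2-one
Conditions: Et3N, DMAP (cat.), CH2Cl2, 0 °C → rt
Reagents that add atoms: none
Why: DMAP-catalysed N-acylation of an oxazolidinone by an acid chloride is routine and gives the imide needed for soft enolisation, with no stereocentre formed.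

**Step 2**
Reactants: 3 3-(pent-4-enoyl)oxazolidin-2-one; 4 3,4-bis(benzyloxy)benzaldehyde
Product: 7 rac-3-[(2S*)-2-{(S*)-[3,4-bis(benzyloxy)phenyl](hydroxy)methyl}pent-4-enoyl]oxazolidin-2-one (syn aldol), via boron enolate 5 (not isolated), via boron aldolate 6 (not isolated)
Conditions: Bu2BOTf, Et3N, CH2Cl2, 0 °C; 4, −78 → 0 °C; then pH 7 buffer, MeOH, 30% H2O2, 0 °C
Reagents that add atoms: none
Why: In this boron-mediated (Evans-type) syn aldol, soft enolisation gives the Z-enolate 5, which adds to 4 through a closed chair transition state and sets C4 and C5 (target numbering) syn, the relationship that later places the C5 aryl group trans to the C4 CH2O arm.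

**Step 3**
Reactants: 7 syn aldol
Product: 8 rac-3-[(2S*)-2-{(S*)-[3,4-bis(benzyloxy)phenyl](tert-butyldimethylsilyloxy)methyl}pent-4-enoyl]oxazolidin-2-one
Conditions: TBSOTf, 2,6-lutidine, CH2Cl2, 0 °C
Reagents that add atoms: tert-butyldimethylsilyl triflate, CC(C)(C)[Si](C)(C)OS(=O)(=O)C(F)(F)F
Why: Silyl triflate/lutidine silylation of a hindered secondary alcohol is standard, stops retro-aldol cleavage and masks the benzylic hydroxyl so that only the primary hydroxyl can close the lactol in step 5.

**Step 4**
Reactants: 8 silylated aldol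
Product: 9 rac-(2R*)-2-{(S*)-[3,4-bis(benzyloxy)phenyl](tert-butyldimethylsilyloxy)methyl}pent-4-en-1-ol
Conditions: LiBH4, MeOH (1 equiv), THF, 0 °C
Reagents that add atoms: none
Why: Reductive removal of the N-acyl oxazolidinone with lithium borohydride attacks the more electrophilic exocyclic carbonyl, leaves alkene, silyl ether and benzyl ethers intact, and does not touch either stereocentre.

**Step 5**
Reactants: 9 homoallylic-type primary alcohol
Product: 12 rac-(4R*)-4-{(S*)-[3,4-bis(benzyloxy)phenyl](tert-butyldimethylsilyloxy)methyl}tetrahydrofuran-2-ol (anomeric mixture), via triol 10 (not isolated), via hydroxy aldehyde 11 (not isolated)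
Conditions: OsO4 (cat.), NaIO4, 2,6-lutidine, 1,4-dioxane–H2O, rt
Reagents that add atoms: osmium tetroxide, O=[Os](=O)(=O)=O (delivers the oxygen); sodium periodate, [Na+].[O-]I(=O)(=O)=O (terminal oxygen source)
Why: Lemieux–Johnson cleavage removes the terminal CH2 of the only alkene while sparing the electron-rich arenes, and the resulting γ-hydroxy aldehyde 11 closes spontaneously to the five-membered lactol, whose anomeric configuration is irrelevant.

**Step 6**
Reactants: 12 lactol
Product: 14 rac-tert-butyl{(S*)-[3,4-bis(benzyloxy)phenyl][(3R*)-2,3-dihydrofuran-3-yl]methoxy}dimethylsilane, via anomeric mesylate 13 (not isolated)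
Conditions: MsCl, Et3N (excess), CH2Cl2, −40 °C → reflux
Reagents that add atoms: none
Why: Mesylation–elimination of a lactol is the usual entry to 2,3-dihydrofurans and furanoid glycals, and since only the ring CH2 next to the anomeric carbon carries β-hydrogens the enol-ether double bond can form in one position only.

**Step 7**
Reactants: 14 silylated dihydrofuran
Product: 15 rac-(S*)-[3,4-bis(benzyloxy)phenyl][(3R*)-2,3-dihydrofuran-3-yl]methanol
Conditions: TBAF, THF, 0 °C → rt; chromatography on Et3N-deactivated silica
Reagents that add atoms: none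
Why: Fluoride-induced desilylation runs under non-acidic conditions, so the acid-sensitive enol ether and both stereocentres should survive.

**Step 8**
Reactants: 4 3,4-bis(benzyloxy)benzaldehyde
Product: 16 3,4-bis(benzyloxy)benzaldehyde dimethyl acetal
Conditions: HC(OMe)3, p-TsOH·H2O (cat.), MeOH, rt; Et3N quench
Reagents that add atoms: trimethyl orthoformate, COC(OC)OC; methanol, CO
Why: Acid-catalysed acetalisation with the orthoformate as water scavenger is routine for electron-rich benzaldehydes.

**Step 9**
Reactants: 15 aryl(2,3-dihydrofuran-3-yl)methanol; 16 aryl aldehyde dimethyl acetal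
Product: 19 rac-(1R*,2S*,4R*,5R*)-2,4-bis[3,4-bis(benzyloxy)phenyl]-6-methoxy-3,7-dioxabicyclo[3.3.0]octane (cis-fused; both aryl groups exo; C6 epimers), via trimethylsilyl ether 17 (not isolated), via mixed acetal 18 (not isolated)
Conditions: TMSOTf (1.3 equiv), 2,6-di-tert-butyl-4-methylpyridine (DTBMP, 1.2 equiv), CH2Cl2, −78 → 0 °C; Et3N quench
Reagents that add atoms: none
Why: TMSOTf/DTBMP silylates the carbinol to 17, the remaining TMSOTf ionises 16, the silyl ether oxygen captures the methoxy-oxocarbenium ion to give mixed acetal 18 (O1–C2), and loss of the second methoxy group gives the (E)-O1=C2 oxocarbenium ion, whose carbon is attacked by the enol-ether β-carbon (C2–C3) before TMSOMe caps the new ring-B oxocarbenium ion as the methyl acetal and returns TMSOTf. The closest known reaction type is silyl-triflate-catalysed silyl ether/acetal exchange followed by an intramolecular Mukaiyama-aldol-like (Prins-type) addition of a cyclic enol ether, which is established for (2,3-dihydrofuran-3-yl)methanols and aryl aldehyde acetals. The single ring closed is the tetrahydrofuran O1–C2–C3–C4–C5, formally 5-endo-trig at the oxocarbenium bond and exo with respect to the enol-ether double bond, a mode that cationic electrophiles and strongly polarised π-nucleophiles tolerate. C3 is controlled by the tether, because the three-atom link C4–C5–O1 can bring C2 only to the dihydrofuran face that bears the side chain, so the bicycle is cis-fused and C3/C4 are cis; C2 is controlled by the convex shape of that bicycle, and because re-ionisation of the methyl acetal makes C2–C3 formation reversible, warming to 0 °C should carry any endo-aryl closure product over to the exo,exo isomer, while the acetal carbon forms as a mixture that step 10 erases and C5 keeps its already favoured exo aryl group. The step needs O-alkylation before C-alkylation by the acetal-derived cation and attack through the β- rather than the α-carbon of the enol ether; the first is secured by fast reversible exchange at oxygen with an intramolecular follow-up, the second by the oxygen-polarised double bond, which also disfavours a 2-oxonia-Cope shift. DTBMP keeps the medium aprotic so that the enol ether is not protonated.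

**Step 10**
Reactants: 19 bicyclic methyl acetal
Product: 21 meso-[(2R,3S,4R,5S)-2,5-bis[3,4-bis(benzyloxy)phenyl]tetrahydrofuran-3,4-diyl]dimethanol, via bicyclic lactol 20 (not isolated)
Conditions: 1 M aq HCl, THF, rt; then NaHCO3 (to pH 8), NaBH4, 0 °C
Reagents that add atoms: water, O
Why: Acid hydrolysis of the 2-alkoxytetrahydrofuran acetal is much faster than ionisation of the ring-A benzylic ethers, and borohydride reduction of the lactol through its hydroxy aldehyde form at 0 °C opens ring B to the two cis CH2OH arms before C3 can epimerise, so both enantiomers of 19 converge on one achiral diol.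

**Step 11**
Reactants: 21 meso diol
Product: 22 meso-[(2R,3S,4R,5S)-2,5-bis[3,4-bis(benzyloxy)phenyl]tetrahydrofuran-3,4-diyl]bis(methylene) diacetate
Conditions: Ac2O, pyridine, DMAP (cat.), CH2Cl2, rt
Reagents that add atoms: acetic anhydride, CC(=O)OC(C)=O
Why: DMAP-catalysed acetylation of two primary alcohols is routine, and its basic medium avoids the acid under which a free CH2OH could capture a benzylic cation and reorganise the skeleton.

**Step 12**
Reactants: 22 tetrabenzyl diacetate
Product: 23 meso-[(2R,3S,4R,5S)-2,5-bis(3,4-dihydroxyphenyl)tetrahydrofuran-3,4-diyl]bis(methylene) diacetate (CNP0416169.1)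
Conditions: H2 (1 atm), 10% Pd/C, EtOAc, rt, stopped after uptake of 4 equiv H2; filtration under argon
Reagents that add atoms: none
Why: Catalytic hydrogenolysis cleaves aryl benzyl ethers faster than the dialkyl-type benzylic ethers of ring A in a neutral aprotic solvent at atmospheric pressure, and it leaves the acetates and all four stereocentres untouched.

**Compound list**

1 | oxazolidin-2-one | O=C1NCCO1 | starting material
2 | pent-4-enoyl chloride | C=CCCC(=O)Cl | starting material
3 | 3-(pent-4-enoyl)oxazolidin-2-one | C=CCCC(=O)N1CCOC1=O | intermediate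
4 | 3,4-bis(benzyloxy)benzaldehyde | O=Cc1ccc(OCc2ccccc2)c(OCc2ccccc2)c1 | starting material
5 | (Z)-dibutylboron enolate of 3 (not isolated) | C=CC/C=C(\OB(CCCC)CCCC)N1CCOC1=O | intermediate
6 | dibutylboron aldolate of 7 (not isolated) | CCCCB(CCCC)O[C@H](c1ccc(OCc2ccccc2)c(OCc2ccccc2)c1)[C@H](CC=C)C(=O)N1CCOC1=O | intermediate
7 | rac-3-[(2S*)-2-{(S*)-[3,4-bis(benzyloxy)phenyl](hydroxy)methyl}pent-4-enoyl]oxazolidin-2-one (syn) | O[C@H](c1ccc(OCc2ccccc2)c(OCc2ccccc2)c1)[C@H](CC=C)C(=O)N1CCOC1=O | intermediate
8 | TBS ether of 7 | CC(C)(C)[Si](C)(C)O[C@H](c1ccc(OCc2ccccc2)c(OCc2ccccc2)c1)[C@H](CC=C)C(=O)N1CCOC1=O | intermediate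
9 | rac-(2R*)-2-{(S*)-[3,4-bis(benzyloxy)phenyl](tert-butyldimethylsilyloxy)methyl}pent-4-en-1-ol | CC(C)(C)[Si](C)(C)O[C@H](c1ccc(OCc2ccccc2)c(OCc2ccccc2)c1)[C@H](CC=C)CO | intermediate
10 | rac-(4R*)-4-{(S*)-[3,4-bis(benzyloxy)phenyl](tert-butyldimethylsilyloxy)methyl}pentane-1,2,5-triol (C2 epimers, not isolated) | CC(C)(C)[Si](C)(C)O[C@H](c1ccc(OCc2ccccc2)c(OCc2ccccc2)c1)[C@H](CC(O)CO)CO | intermediate
11 | rac-(3R*)-3-{(S*)-[3,4-bis(benzyloxy)phenyl](tert-butyldimethylsilyloxy)methyl}-4-hydroxybutanal (not isolated) | CC(C)(C)[Si](C)(C)O[C@H](c1ccc(OCc2ccccc2)c(OCc2ccccc2)c1)[C@H](CC=O)CO | intermediate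
12 | rac-(4R*)-4-{(S*)-[3,4-bis(benzyloxy)phenyl](tert-butyldimethylsilyloxy)methyl}tetrahydrofuran-2-ol (anomers) | CC(C)(C)[Si](C)(C)O[C@H](c1ccc(OCc2ccccc2)c(OCc2ccccc2)c1)[C@H]1COC(O)C1 | intermediate
13 | 2-O-methanesulfonate of 12 (not isolated) | CC(C)(C)[Si](C)(C)O[C@H](c1ccc(OCc2ccccc2)c(OCc2ccccc2)c1)[C@H]1COC(OS(C)(=O)=O)C1 | intermediate
14 | rac-tert-butyl{(S*)-[3,4-bis(benzyloxy)phenyl][(3R*)-2,3-dihydrofuran-3-yl]methoxy}dimethylsilane | CC(C)(C)[Si](C)(C)O[C@H](c1ccc(OCc2ccccc2)c(OCc2ccccc2)c1)[C@H]1COC=C1 | intermediate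
15 | rac-(S*)-[3,4-bis(benzyloxy)phenyl][(3R*)-2,3-dihydrofuran-3-yl]methanol | O[C@H](c1ccc(OCc2ccccc2)c(OCc2ccccc2)c1)[C@H]1COC=C1 | intermediate
16 | 3,4-bis(benzyloxy)benzaldehyde dimethyl acetal | COC(OC)c1ccc(OCc2ccccc2)c(OCc2ccccc2)c1 | intermediate
17 | trimethylsilyl ether of 15 (not isolated) | C[Si](C)(C)O[C@H](c1ccc(OCc2ccccc2)c(OCc2ccccc2)c1)[C@H]1COC=C1 | intermediate
18 | mixed methyl acetal of 15 with the aryl aldehyde (acetal epimers, not isolated) | COC(O[C@H](c1ccc(OCc2ccccc2)c(OCc2ccccc2)c1)[C@H]1COC=C1)c1ccc(OCc2ccccc2)c(OCc2ccccc2)c1 | intermediate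
19 | rac-(1R*,2S*,4R*,5R*)-2,4-bis[3,4-bis(benzyloxy)phenyl]-6-methoxy-3,7-dioxabicyclo[3.3.0]octane (cis-fused, aryl groups exo, C6 epimers) | COC1OC[C@@H]2[C@@H](c3ccc(OCc4ccccc4)c(OCc4ccccc4)c3)O[C@@H](c3ccc(OCc4ccccc4)c(OCc4ccccc4)c3)[C@H]12 | intermediate
20 | rac-(1R*,2S*,4R*,5R*)-2,4-bis[3,4-bis(benzyloxy)phenyl]-3,7-dioxabicyclo[3.3.0]octan-6-ol (C6 epimers, not isolated) | OC1OC[C@@H]2[C@@H](c3ccc(OCc4ccccc4)c(OCc4ccccc4)c3)O[C@@H](c3ccc(OCc4ccccc4)c(OCc4ccccc4)c3)[C@H]12 | intermediate
21 | meso-[(2R,3S,4R,5S)-2,5-bis[3,4-bis(benzyloxy)phenyl]tetrahydrofuran-3,4-diyl]dimethanol | OC[C@@H]1[C@H](CO)[C@@H](c2ccc(OCc3ccccc3)c(OCc3ccccc3)c2)O[C@H]1c1ccc(OCc2ccccc2)c(OCc2ccccc2)c1 | intermediate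
22 | meso-[(2R,3S,4R,5S)-2,5-bis[3,4-bis(benzyloxy)phenyl]tetrahydrofuran-3,4-diyl]bis(methylene) diacetate | CC(=O)OC[C@@H]1[C@H](COC(C)=O)[C@@H](c2ccc(OCc3ccccc3)c(OCc3ccccc3)c2)O[C@H]1c1ccc(OCc2ccccc2)c(OCc2ccccc2)c1 | intermediate
23 | meso-[(2R,3S,4R,5S)-2,5-bis(3,4-dihydroxyphenyl)tetrahydrofuran-3,4-diyl]bis(methylene) diacetate | CC(=O)OC[C@@H]1[C@H](COC(C)=O)[C@@H](c2ccc(O)c(O)c2)O[C@H]1c1ccc(O)c(O)c1 | target

**Totals**

Total step count: 12.
Longest linear sequence: 11 (steps 1–7 and 9–12). Step 8 is a one-step branch from 4.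

**Steps most likely to fail**

Risk 1, step 9.
- What may go wrong: the cation from 16 may alkylate the enol ether of another molecule before exchange at the hindered secondary oxygen has taken place. The benzylic C5–O bond may ionise, with loss of the C5 configuration or elimination and aromatisation of ring B. Closure may also stall at the kinetic endo-aryl stage.
- Fallback: O1–C2 is formed without acid, and only the C2–C3 closure is left to the Lewis acid. It sets out from 15.
- Esterification with commercial 3,4-bis(benzyloxy)benzoic acid (EDC, DMAP, CH2Cl2) should give the benzoate ester F1.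
- DIBAL-H at −78 °C, with trapping of the aluminium hemiacetal by Ac2O/pyridine/DMAP, should give the α-acetoxy ether F2.
- BF3·OEt2 in CH2Cl2 at −78 °C ionises only the acetate. The same O1=C2 oxocarbenium ion closes onto the enol ether, and acetate returns to give the bicyclic anomeric acetate F3.
- K2CO3 in MeOH removes the acetyl group, and the sequence comes back to the route at lactol 20 (borohydride stage of step 10).

Risk 2, step 6.
- What may go wrong: the anomeric mesylate may revert to lactol on work-up or couple with unreacted lactol to a bis-acetal. The enol ether may also add acid from the ammonium salts during the reflux.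
- Fallback: ionisation/base-induced elimination is replaced by a thermal syn elimination. It sets out from 12.
- Diphenyl disulfide and Bu3P (CH2Cl2, rt) should give the phenyl thioacetal F4.
- mCPBA (CH2Cl2, −78 °C) should give the sulfoxide F5.
- Heating in toluene with iPr2NEt should eliminate across the only position that has β-hydrogens, coming back to the route at 14.

Risk 3, step 12.
- What may go wrong: once the phenols are free, the ring-A C2–O1 and C5–O1 bonds, benzylic to para-oxygenated arenes, may undergo hydrogenolysis. The catechols may oxidise in air during filtration.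
- Fallback: a non-reductive dealkylation. It sets out from 22.
- BCl3 with pentamethylbenzene as benzyl-cation scavenger (CH2Cl2, −78 °C, MeOH quench) should cleave the four aryl benzyl ethers in the presence of the acetates and arrive directly at 23.
- No new compound is made on the way (F0). Any reversible opening of ring A should re-close to the favoured 2,3-trans/4,5-trans arrangement.

**Further compounds**

F1 | step 9 | rac-(S*)-[3,4-bis(benzyloxy)phenyl][(3R*)-2,3-dihydrofuran-3-yl]methyl 3,4-bis(benzyloxy)benzoate | O=C(O[C@H](c1ccc(OCc2ccccc2)c(OCc2ccccc2)c1)[C@H]1COC=C1)c1ccc(OCc2ccccc2)c(OCc2ccccc2)c1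
F2 | step 9 | rac-[3,4-bis(benzyloxy)phenyl]{(S*)-[3,4-bis(benzyloxy)phenyl][(3R*)-2,3-dihydrofuran-3-yl]methoxy}methyl acetate (acetal epimers) | CC(=O)OC(O[C@H](c1ccc(OCc2ccccc2)c(OCc2ccccc2)c1)[C@H]1COC=C1)c1ccc(OCc2ccccc2)c(OCc2ccccc2)c1
F3 | step 9 | rac-(1R*,2S*,4R*,5R*)-2,4-bis[3,4-bis(benzyloxy)phenyl]-3,7-dioxabicyclo[3.3.0]octan-6-yl acetate (C6 epimers) | CC(=O)OC1OC[C@@H]2[C@@H](c3ccc(OCc4ccccc4)c(OCc4ccccc4)c3)O[C@@H](c3ccc(OCc4ccccc4)c(OCc4ccccc4)c3)[C@H]12
F4 | step 6 | rac-tert-butyl{(S*)-[3,4-bis(benzyloxy)phenyl][(3R*)-5-(phenylsulfanyl)tetrahydrofuran-3-yl]methoxy}dimethylsilane (C5 epimers) | CC(C)(C)[Si](C)(C)O[C@H](c1ccc(OCc2ccccc2)c(OCc2ccccc2)c1)[C@H]1COC(Sc2ccccc2)C1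
F5 | step 6 | rac-tert-butyl{(S*)-[3,4-bis(benzyloxy)phenyl][(3R*)-5-(phenylsulfinyl)tetrahydrofuran-3-yl]methoxy}dimethylsilane (epimers at C5 and sulfur) | CC(C)(C)[Si](C)(C)O[C@H](c1ccc(OCc2ccccc2)c(OCc2ccccc2)c1)[C@H]1COC(S(=O)c2ccccc2)C1
F0 | step 12 | none | none
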